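The plan cuts ring A off at C1–C10 and C4–C5, leaving a ring-B cyclohexanone. It exploits the fact that C8, C9 and quaternary C10 are contiguous on ring B: the C8 carbinol, taken from the tertiary alcohol carbon of (S)-linalool, steers the side chain onto C9, and C9 in turn steers the annulation at C10. In one operation the key step joins ethyl vinyl ketone to C10 (Mukaiyama–Michael) and closes ring A by aldol condensation, creating the C10 stereocentre. Its precursor is the C5–C10 trimethylsilyl enol ether of a 2-methyl-3-alkyl-4-methyl-4-silyloxycyclohexanone carrying the complete, protected C11–C15 chain.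

Key step: step 11

Remark (assumption): labdane numbering is used for all ring compounds (C18 is the C4 carbon trans to C20), and methyl hydrogen (R)-3-methylglutarate and (S)-(+)-linalool are taken as purchasable enantioenriched materials.

Step 1
Reactants: 1 methyl hydrogen (R)-3-methylglutarate
Product: 2 methyl (3R)-5-hydroxy-3-methylpentanoate
Conditions: BH3·SMe2, THF, −10 °C → rt; aqueous work-up, used crude
Reagents that add atoms: none
Why: Chemoselective borane reduction, in which BH3 reduces the carboxylic acid much faster than the methyl ester, so the two arms at the future C13 are differentiated without touching any bond to the stereocentre.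

Step 2
Reactants: 2 methyl (3R)-5-hydroxy-3-methylpentanoate
Product: 3 methyl (3R)-3-methyl-5-(triisopropylsilyloxy)pentanoate
Conditions: TIPSCl, imidazole, DMF, rt
Reagents that add atoms: triisopropylsilyl chloride, CC(C)[Si](Cl)(C(C)C)C(C)C
Why: Standard silyl ether formation on the primary alcohol, done on the crude hydroxy ester before it can lactonise; TIPS is chosen over a smaller silyl group because this C15 ether must outlast BF3, methoxide, Li/NH3 and hydrazone formation, keeping C15 masked until C18 is esterified.

Step 3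
Reactants: 3 methyl (3R)-3-methyl-5-(triisopropylsilyloxy)pentanoate
Product: 4 (3S)-3-methyl-5-(triisopropylsilyloxy)pentan-1-ol
Conditions: LiAlH4, Et2O, 0 °C
Reagents that add atoms: none
Why: Hydride reduction of the ester to the primary alcohol, to which the TIPS ether and the stereocentre are inert (the descriptor changes only through CIP priorities).

Step 4
Reactants: 4 (3S)-3-methyl-5-(triisopropylsilyloxy)pentan-1-ol
Product: 5 (3R)-5-bromo-3-methylpentyl triisopropylsilyl ether
Conditions: CBr4, PPh3, CH2Cl2, 0 °C
Reagents that add atoms: carbon tetrabromide, BrC(Br)(Br)Br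
Why: Appel bromination converts the primary alcohol into the bromide by SN2 at a carbon remote from the stereocentre, under neutral conditions that spare the silyl ether.

Step 5
Reactants: 6 (S)-(+)-linalool
Product: 7 (S)-linalool triethylsilyl ether
Conditions: TESOTf, 2,6-lutidine, CH2Cl2, −78 → 0 °C
Reagents that add atoms: triethylsilyl trifluoromethanesulfonate, CC[Si](CC)(CC)OS(=O)(=O)C(F)(F)F
Why: Silylation of the hindered tertiary allylic alcohol with a silyl triflate and a hindered base breaks no bond to the carbinol carbon (future C8), so its S configuration is carried through; the small TES group is chosen because O8 will later sit axial close to the reacting C10.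

Step 6
Reactants: 7 (S)-linalool triethylsilyl ether
Product: 8 (4S)-4-methyl-4-(triethylsilyloxy)hex-5-enal
Conditions: O3 (to the Sudan Red 7B end-point), CH2Cl2/MeOH, −78 °C; PPh3, −78 °C → rt
Reagents that add atoms: ozone, [O-][O+]=O
Why: Chemoselective ozonolysis, in which the electron-rich trisubstituted alkene is cleaved well before the monosubstituted vinyl group deactivated by the allylic silyloxy substituent, and reductive work-up gives the aldehyde.

Step 7
Reactants: 8 (4S)-4-methyl-4-(triethylsilyloxy)hex-5-enal
Product: 9 (6S)-2,6-dimethyl-6-(triethylsilyloxy)octa-1,7-dien-3-ol (both C3 epimers)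
Conditions: isopropenylmagnesium bromide, THF, −78 → 0 °C; aq. NH4Cl
Reagents that add atoms: isopropenylmagnesium bromide, CC(=C)[Mg]Br
Why: Grignard 1,2-addition to the aldehyde, whose new carbinol centre forms as a mixture that is of no consequence because it is oxidised in step 8.

Step 8
Reactants: 9 (6S)-2,6-dimethyl-6-(triethylsilyloxy)octa-1,7-dien-3-ol (both C3 epimers)
Product: 10 (6S)-2,6-dimethyl-6-(triethylsilyloxy)octa-1,7-dien-3-one
Conditions: Dess–Martin periodinane, NaHCO3, CH2Cl2, 0 °C → rt
Reagents that add atoms: none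
Why: Dess–Martin oxidation of the secondary allylic alcohol under buffered, non-acidic conditions should give the α-methylene ketone without isomerisation or loss of the TES ether.

Step 9
Reactants: 10 (6S)-2,6-dimethyl-6-(triethylsilyloxy)octa-1,7-dien-3-one
Product: 11 (4S)-2,4-dimethyl-4-(triethylsilyloxy)cyclohex-2-en-1-one
Conditions: Grubbs second-generation catalyst (5 mol %), toluene (0.01 M), 80 °C
Reagents that add atoms: none
Why: Ring-closing metathesis, in which the ruthenium carbene loads on the monosubstituted vinyl group and closes on the 1,1-disubstituted enone alkene to give the six-membered 2-methyl enone with loss of ethylene, the quaternary carbinol keeping its configuration.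

Step 10
Reactants: 11 (4S)-2,4-dimethyl-4-(triethylsilyloxy)cyclohex-2-en-1-one; 5 (3R)-5-bromo-3-methylpentyl triisopropylsilyl ether
Product: 13 (3S,4S)-2,4-dimethyl-3-[(3S)-3-methyl-5-(triisopropylsilyloxy)pentyl]-4-(triethylsilyloxy)-1-(trimethylsilyloxy)cyclohex-1-ene (the C5–C10 enol ether; 8S,9S,13S), via alkylmagnesium bromide 12 (not isolated)
Conditions: 5, Mg, THF, rt; then CuBr·SMe2 (10 mol %), HMPA, TMSCl, 11, THF, −78 → −40 °C; Et3N, cold aq. NaHCO3, used crude
Reagents that add atoms: chlorotrimethylsilane, C[Si](C)(C)Cl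
Why: Copper-catalysed conjugate addition of a Grignard reagent accelerated by TMSCl/HMPA, which tolerates α- and γ-substituted cyclohexenones and traps the enolate regiospecifically as the C5–C10 silyl enol ether; the new C9 stereocentre is set by axial attack anti to the pseudoaxial C8 silyloxy group (the face preferred by 4-silyloxycyclohex-2-enones), so the chain ends trans to O8 and cis to C17.

Step 11
Reactants: 13 the C5–C10 trimethylsilyl enol ether (8S,9S,13S); 14 ethyl vinyl ketone
Product: 17 (4aS,5S,6S)-1,4a,6-trimethyl-5-[(3S)-3-methyl-5-(triisopropylsilyloxy)pentyl]-6-(triethylsilyloxy)-4,4a,5,6,7,8-hexahydronaphthalen-2(3H)-one (the 4-methyl-4-en-3-one; 8S,9S,10S,13S), via 1,5-diketone 15 (not isolated), via ketol 16 (not isolated)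
Conditions: (i) 14, BF3·OEt2, i-PrOH, CH2Cl2, −78 °C; aq. NaHCO3; (ii) crude 15, NaOMe, MeOH, 55 °C
Reagents that add atoms: none
Why: BF3-activated ethyl vinyl ketone is attacked by C10 of the tetrasubstituted silyl enol ether (Mukaiyama–Michael addition, bond C1–C10), the trimethylsilyl group passing to isopropanol to leave diketone 15, and methoxide then generates the C4 enolate of the ethyl ketone, which adds to the C5 carbonyl and dehydrates through ketol 16 (bond C4–C5). The closest known reaction type is the Lewis-acid Michael addition of regiodefined trimethylsilyl enol ethers of 2-methylcyclohexanones to alkyl vinyl ketones followed by base-mediated aldol condensation, i.e. a Robinson annulation in two stages, as used to make cis-vicinally substituted octalones from 2,3-dialkylcyclohexanones. Ring A closes by a 6-(enolendo)-exo-trig aldol addition. The single new stereocentre, quaternary C10, is controlled by C9: allylic strain with the C10 methyl holds the C9 chain pseudoaxial, so the acceptor adds axially to the opposite face and C20 ends cis to C11. The step needs this facial selectivity, secured by the neighbouring C9 substituent (itself fixed by C8), and attack through C10 instead of C6, secured by the enol ether regiochemistry set in step 10.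

Step 12
Reactants: 17 the 4-methyl-4-en-3-one (8S,9S,10S,13S)
Product: 19 (4S,5S,8S,9S,10R,13S)-18-hydroxy-8-(triethylsilyloxy)-15-(triisopropylsilyloxy)labdan-3-one, via lithium enolate 18 (not isolated)
Conditions: Li, NH3(l)/THF, t-BuOH (1 equiv), −78 → −33 °C; isoprene; NH3 off, THF; CH2O (g, from cracked paraformaldehyde), −78 °C; aq. NH4Cl
Reagents that add atoms: formaldehyde, C=O
Why: Dissolving-metal reduction of the enone with enolate trapping (reductive alkylation), in which axial protonation at C5 gives the trans-decalin with H5 anti to C20 and leaves the C3–C4 lithium enolate regiospecifically, and formaldehyde then adds to C4 on the face away from the axial C10 methyl, so the CH2OH group (C18) is equatorial and the C4 methyl axial, as in known reductive hydroxymethylations of 4-methyl-Δ4-3-keto decalins.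

Step 13
Reactants: 19 (4S,5S,8S,9S,10R,13S)-18-hydroxy-8-(triethylsilyloxy)-15-(triisopropylsilyloxy)labdan-3-one
Product: 20 C3 p-toluenesulfonylhydrazone of 19 (stereocentres as in 19)
Conditions: TsNHNH2, EtOH, 70 °C
Reagents that add atoms: p-toluenesulfonyl hydrazide, Cc1ccc(cc1)S(=O)(=O)NN
Why: Tosylhydrazone formation is a weakly acidic condensation that avoids the base-induced retro-aldol loss of formaldehyde from the β-hydroxy ketone and so makes a protecting group on O18 unnecessary, with no stereocentre affected.

Step 14
Reactants: 20 C3 p-toluenesulfonylhydrazone of 19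
Product: 21 (4S,5S,8S,9S,10R,13S)-8-(triethylsilyloxy)-15-(triisopropylsilyloxy)labdan-18-ol
Conditions: catecholborane, CHCl3, 0 °C → rt; then NaOAc·3H2O, 60 °C
Reagents that add atoms: none
Why: Caglioti-type reduction of the tosylhydrazone with catecholborane, followed by acetate-induced loss of sulfinate and dinitrogen from the diazene, should convert C3 into CH2 under near-neutral conditions that leave both silyl ethers and all stereocentres untouched (the free O18 is only transiently borylated).

Step 15
Reactants: 21 (4S,5S,8S,9S,10R,13S)-8-(triethylsilyloxy)-15-(triisopropylsilyloxy)labdan-18-ol; 22 angelic acid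
Product: 24 (4S,5S,8S,9S,10R,13S)-8-(triethylsilyloxy)-15-(triisopropylsilyloxy)labdan-18-yl angelate, via mixed anhydride 23 (not isolated)
Conditions: 22, 2,4,6-trichlorobenzoyl chloride, Et3N, toluene, rt; then 21, toluene, 80 °C
Reagents that add atoms: none
Why: Yamaguchi-type esterification through the mixed 2,4,6-trichlorobenzoic anhydride is the established way to introduce an angelate without Z→E isomerisation, and only the primary C18 hydroxyl is free because O15 and the tertiary O8 are silylated.

Step 16
Reactants: 24 (4S,5S,8S,9S,10R,13S)-8-(triethylsilyloxy)-15-(triisopropylsilyloxy)labdan-18-yl angelate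
Product: 25 (4S,5S,8S,9S,10R,13S)-8,15-dihydroxylabdan-18-yl (2Z)-2-methylbut-2-enoate (CNP0150844.1)
Conditions: HF·pyridine, pyridine, THF, 0 °C → rt
Reagents that add atoms: none
Why: Fluoride-mediated cleavage of both silyl ethers with pyridine-buffered HF·pyridine is mild enough to leave the angelate geometry, the ester and the tertiary C8 alcohol intact.

Compound list

1 | methyl hydrogen (R)-3-methylglutarate [(3R)-5-methoxy-3-methyl-5-oxopentanoic acid] | COC(=O)C[C@H](C)CC(=O)O | starting material
2 | methyl (3R)-5-hydroxy-3-methylpentanoate | COC(=O)C[C@H](C)CCO | intermediate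
3 | methyl (3R)-3-methyl-5-(triisopropylsilyloxy)pentanoate | COC(=O)C[C@H](C)CCO[Si](C(C)C)(C(C)C)C(C)C | intermediate
4 | (3S)-3-methyl-5-(triisopropylsilyloxy)pentan-1-ol | OCC[C@H](C)CCO[Si](C(C)C)(C(C)C)C(C)C | intermediate
5 | (3R)-5-bromo-3-methylpentyl triisopropylsilyl ether | BrCC[C@H](C)CCO[Si](C(C)C)(C(C)C)C(C)C | intermediate
6 | (S)-(+)-linalool [(3S)-3,7-dimethylocta-1,6-dien-3-ol] | CC(C)=CCC[C@](C)(O)C=C | starting material
7 | (S)-linalool triethylsilyl ether | CC(C)=CCC[C@](C)(O[Si](CC)(CC)CC)C=C | intermediate
8 | (4S)-4-methyl-4-(triethylsilyloxy)hex-5-enal | O=CCC[C@](C)(O[Si](CC)(CC)CC)C=C | intermediate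
9 | (6S)-2,6-dimethyl-6-(triethylsilyloxy)octa-1,7-dien-3-ol (both C3 epimers) | CC(=C)C(O)CC[C@](C)(O[Si](CC)(CC)CC)C=C | intermediate
10 | (6S)-2,6-dimethyl-6-(triethylsilyloxy)octa-1,7-dien-3-one | CC(=C)C(=O)CC[C@](C)(O[Si](CC)(CC)CC)C=C | intermediate
11 | (4S)-2,4-dimethyl-4-(triethylsilyloxy)cyclohex-2-en-1-one | CC1=C[C@@](C)(O[Si](CC)(CC)CC)CCC1=O | intermediate
12 | [(3R)-3-methyl-5-(triisopropylsilyloxy)pentyl]magnesium bromide | Br[Mg]CC[C@H](C)CCO[Si](C(C)C)(C(C)C)C(C)C | intermediate
13 | (3S,4S)-2,4-dimethyl-3-[(3S)-3-methyl-5-(triisopropylsilyloxy)pentyl]-4-(triethylsilyloxy)-1-(trimethylsilyloxy)cyclohex-1-ene (C5–C10 enol ether; chain trans to O8) | C[Si](C)(C)OC1=C(C)[C@H](CC[C@H](C)CCO[Si](C(C)C)(C(C)C)C(C)C)[C@@](C)(O[Si](CC)(CC)CC)CC1 | intermediate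
14 | ethyl vinyl ketone (pent-1-en-3-one) | CCC(=O)C=C | starting material
15 | (2S,3S,4S)-2,4-dimethyl-3-[(3S)-3-methyl-5-(triisopropylsilyloxy)pentyl]-2-(3-oxopentyl)-4-(triethylsilyloxy)cyclohexan-1-one (C20 cis to the C9 chain) | CCC(=O)CC[C@]1(C)C(=O)CC[C@](C)(O[Si](CC)(CC)CC)[C@H]1CC[C@H](C)CCO[Si](C(C)C)(C(C)C)C(C)C | intermediate
16 | ring-A ketol, 5-hydroxy-4-methyl-3-one (C4/C5 epimers; other centres as in 17) | CC1C(=O)CC[C@]2(C)C1(O)CC[C@](C)(O[Si](CC)(CC)CC)[C@H]2CC[C@H](C)CCO[Si](C(C)C)(C(C)C)C(C)C | intermediate
17 | (4aS,5S,6S)-1,4a,6-trimethyl-5-[(3S)-3-methyl-5-(triisopropylsilyloxy)pentyl]-6-(triethylsilyloxy)-4,4a,5,6,7,8-hexahydronaphthalen-2(3H)-one (4-methyl-4-en-3-one; 8S,9S,10S,13S) | O=C1CC[C@]2(C)C(=C1C)CC[C@](C)(O[Si](CC)(CC)CC)[C@H]2CC[C@H](C)CCO[Si](C(C)C)(C(C)C)C(C)C | intermediate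
18 | C3–C4 lithium enolate of the trans-decalin (H5 anti to C20) | CC1=C(O[Li])CC[C@]2(C)[C@@H]1CC[C@](C)(O[Si](CC)(CC)CC)[C@H]2CC[C@H](C)CCO[Si](C(C)C)(C(C)C)C(C)C | intermediate
19 | (4S,5S,8S,9S,10R,13S)-18-hydroxy-8-(triethylsilyloxy)-15-(triisopropylsilyloxy)labdan-3-one | OC[C@@]1(C)C(=O)CC[C@]2(C)[C@@H]1CC[C@](C)(O[Si](CC)(CC)CC)[C@H]2CC[C@H](C)CCO[Si](C(C)C)(C(C)C)C(C)C | intermediate
20 | C3 p-toluenesulfonylhydrazone of 19 (stereocentres as in 19) | OC[C@@]1(C)C(=NNS(=O)(=O)c3ccc(C)cc3)CC[C@]2(C)[C@@H]1CC[C@](C)(O[Si](CC)(CC)CC)[C@H]2CC[C@H](C)CCO[Si](C(C)C)(C(C)C)C(C)C | intermediate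
21 | (4S,5S,8S,9S,10R,13S)-8-(triethylsilyloxy)-15-(triisopropylsilyloxy)labdan-18-ol | OC[C@@]1(C)CCC[C@]2(C)[C@@H]1CC[C@](C)(O[Si](CC)(CC)CC)[C@H]2CC[C@H](C)CCO[Si](C(C)C)(C(C)C)C(C)C | intermediate
22 | angelic acid [(2Z)-2-methylbut-2-enoic acid] | C/C=C(/C)C(=O)O | starting material
23 | angelic 2,4,6-trichlorobenzoic anhydride | C/C=C(/C)C(=O)OC(=O)c1c(Cl)cc(Cl)cc1Cl | intermediate
24 | (4S,5S,8S,9S,10R,13S)-8-(triethylsilyloxy)-15-(triisopropylsilyloxy)labdan-18-yl angelate | C/C=C(/C)C(=O)OC[C@@]1(C)CCC[C@]2(C)[C@@H]1CC[C@](C)(O[Si](CC)(CC)CC)[C@H]2CC[C@H](C)CCO[Si](C(C)C)(C(C)C)C(C)C | intermediate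
25 | (4S,5S,8S,9S,10R,13S)-8,15-dihydroxylabdan-18-yl (2Z)-2-methylbut-2-enoate (CNP0150844.1) | C/C=C(/C)C(=O)OC[C@@]1(C)CCC[C@]2(C)[C@@H]1CC[C@](C)(O)[C@H]2CC[C@H](C)CCO | target

Total step count: 16 (steps 1–4 make the side-chain bromide, steps 5–9 the cyclohexenone, steps 10–16 are common).
Longest linear sequence: 12 steps, from (S)-linalool (steps 5–16).

Steps most likely to fail

1. Step 11 (key step). Protodesilylation of the hindered tetrasubstituted enol ether may outrun C–C bond formation, the vinyl ketone may oligomerise under the Lewis acid, or the facial preference at C10 may be eroded because the axial O8 substituent lies 1,3 to the attacked face. The fallback is an aprotic anionic annulation with a silicon-stabilised acceptor instead of Lewis-acid activation. It sets out from 13, which MeLi (THF, 0 °C → rt) cleaves at the O–Si bond to give the lithium enolate F1. Separately, commercial (1-bromovinyl)trimethylsilane is converted with Mg (THF) into [1-(trimethylsilyl)vinyl]magnesium bromide F2, which adds to propanal to give 2-(trimethylsilyl)pent-1-en-3-ol F3, and Dess–Martin oxidation gives 2-(trimethylsilyl)pent-1-en-3-one F4. F1 is added to F4 at −78 °C, where the α-silyl group stabilises the adduct enolate and suppresses polymerisation, giving after an NH4Cl quench the α-silyl 1,5-diketone F5. NaOMe/MeOH (55 °C) removes the silyl group and effects the aldol condensation, which comes back to the route at 17.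

2. Step 10. Conversion at the β-carbon may be low, since it is flanked by the quaternary C8 and the enone carries an α-methyl group, or the cuprate may discriminate poorly between the silyloxy and methyl faces at C8. The fallback replaces substrate control by catalyst control. It sets out from 11 and Grignard reagent 12 (made from 5 as before): a copper(I) complex of a chiral N-heterocyclic carbene, of the kind established for asymmetric conjugate addition of Grignard reagents to 2-methylcyclohex-2-enones with enolate trapping, is used in Et2O at −30 °C with the ligand antipode that reinforces attack anti to the silyloxy group (to be identified by running both antipodes). This gives the bromomagnesium enolate F6, which is silylated in the same flask with TMSCl/Et3N/HMPA and so comes back to the route at 13.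

3. Step 14. Hydride transfer to the C=N flanked by the quaternary C4 may stall, or the borylated hydrazide may fragment to an alkene instead of the alkane. The fallback is deliberate elimination followed by hydrogenation. It sets out from 20: excess n-BuLi (THF/TMEDA, −78 °C → rt; Shapiro reaction, with one extra equivalent for the O18 alkoxide) gives the C3 vinyllithium F7, which on aqueous quench gives the Δ2 alkene F8. Hydrogenation (H2, Pd/C, EtOAc), for which the molecule holds no other reducible group at this stage, comes back to the route at 21.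

Further compounds

F1 | step 11 | lithium enolate of the ring-B ketone (13 with Li in place of SiMe3) | [Li]OC1=C(C)[C@H](CC[C@H](C)CCO[Si](C(C)C)(C(C)C)C(C)C)[C@@](C)(O[Si](CC)(CC)CC)CC1
F2 | step 11 | [1-(trimethylsilyl)vinyl]magnesium bromide | C=C([Mg]Br)[Si](C)(C)C
F3 | step 11 | 2-(trimethylsilyl)pent-1-en-3-ol | CCC(O)C(=C)[Si](C)(C)C
F4 | step 11 | 2-(trimethylsilyl)pent-1-en-3-one | CCC(=O)C(=C)[Si](C)(C)C
F5 | step 11 | α-silyl 1,5-diketone (15 with SiMe3 on C2; C2 epimers) | CCC(=O)C([Si](C)(C)C)C[C@]1(C)C(=O)CC[C@](C)(O[Si](CC)(CC)CC)[C@H]1CC[C@H](C)CCO[Si](C(C)C)(C(C)C)C(C)C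
F6 | step 10 | bromomagnesium enolate of the ring-B ketone | Br[Mg]OC1=C(C)[C@H](CC[C@H](C)CCO[Si](C(C)C)(C(C)C)C(C)C)[C@@](C)(O[Si](CC)(CC)CC)CC1
F7 | step 14 | C3 vinyllithium (O18 as lithium alkoxide) | [Li]OC[C@@]1(C)C([Li])=CC[C@]2(C)[C@@H]1CC[C@](C)(O[Si](CC)(CC)CC)[C@H]2CC[C@H](C)CCO[Si](C(C)C)(C(C)C)C(C)C
F8 | step 14 | Δ2 alkene, 8-(triethylsilyloxy)-15-(triisopropylsilyloxy)labd-2-en-18-ol | OC[C@@]1(C)C=CC[C@]2(C)[C@@H]1CC[C@](C)(O[Si](CC)(CC)CC)[C@H]2CC[C@H](C)CCO[Si](C(C)C)(C(C)C)C(C)C
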